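**Strategy.** Everything rests on opening the C5–C6 bond of the ten-membered ring together with the lactone O–C12 bond. C6 is an allylic carbinol carbon on the E C4=C5 alkene and lies γ to the lactone carbonyl C12. A single Nozaki–Hiyama–Kishi reaction of an (E)-alkenyl iodide (C5) with a C6 aldehyde therefore closes the cyclodecadiene ring, sets C6 and leaves an alkoxide that acylates itself on the C12 methyl ester, closing the trans-fused γ-lactone ring. The precursor is an open chain carrying the C5 iodide, the Z C1=C10 alkene, the C7–C9 stereotriad (C8 silyl ether, C9 PMB ether), the C6 aldehyde and the C12 ester, built by carboalumination, Z-selective Wittig olefination and an auxiliary-controlled syn aldol.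

Key step: step 15

**Remarks on the chemistry (assumptions)**
- Germacrane numbering is used: ring C1–C10, lactone oxygen on C6, C11–C13 on C7, C14 on C10, C15 on C4. The target is 6R,7S,8R,9R with Z C1=C10 and E C4=C5; the stereocentre of the (S)-glycerate ester becomes C9.
- The C8 and C6 oxygens are both γ to C12. C12 is therefore a tert-butyl ester while C8 is a free aldol hydroxyl, and the C6 acyl group is reduced straight to the aldehyde, so no hydroxy methyl ester that could lactonise early ever exists.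
- C9 is protected as a PMB ether (oxidative release) and C8 as a TBS ether (fluoride release), so the finished cyclodecadiene lactone never meets strong acid.
- The 4-methoxybenzylidene acetal is carried as a mixture of acetal epimers, which converge on reductive opening.

**Route**

Step 1
Reactants: 1 pent-4-yn-1-ol
Product: 3 (4E)-5-iodo-4-methylpent-4-en-1-ol, via alkenylalane 2 (not isolated)
Conditions: Me3Al (3 equiv), Cp2ZrCl2 (0.25 equiv), CH2Cl2, 0 °C to rt; then I2, THF, −30 to 0 °C; aq. potassium sodium tartrate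
Reagents that add atoms: trimethylaluminium, C[Al](C)C; iodine, II
Why: Zirconium-catalysed carboalumination (Negishi) adds CH3 and Al syn across the terminal alkyne with CH3 on the internal carbon, and iododealumination with retention gives only the E iodide (future C4=C5 with C15).

Step 2
Reactants: 3 (4E)-5-iodo-4-methylpent-4-en-1-ol
Product: 4 (1E)-1,5-diiodo-2-methylpent-1-ene
Conditions: I2, PPh3, imidazole, CH2Cl2, 0 °C to rt
Reagents that add atoms: iodine, II
Why: Appel-type iodination: the oxyphosphonium formed from PPh3/I2 is displaced by iodide in an SN2 reaction at the primary carbon, and the alkenyl iodide is inert.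

Step 3
Reactants: 4 (1E)-1,5-diiodo-2-methylpent-1-ene
Product: 5 [(4E)-5-iodo-4-methylpent-4-en-1-yl](triphenyl)phosphonium iodide
Conditions: PPh3, MeCN, 80 °C
Reagents that add atoms: triphenylphosphine, c1ccc(cc1)P(c1ccccc1)c1ccccc1
Why: SN2 quaternisation of PPh3 occurs only at the primary alkyl iodide because the sp2 C–I bond cannot be displaced, giving the salt needed for the Wittig reaction.

Step 4
Reactants: 6 methyl (4S)-2,2-dimethyl-1,3-dioxolane-4-carboxylate
Product: 8 1-[(4S)-2,2-dimethyl-1,3-dioxolan-4-yl]ethan-1-one, via Weinreb amide 7 (not isolated)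
Conditions: MeNHOMe·HCl, i-PrMgCl, THF, −20 °C; then MeMgBr, −20 to 0 °C; aq. NH4Cl
Reagents that add atoms: methylmagnesium bromide, C[Mg]Br; N,O-dimethylhydroxylamine hydrochloride, CNOC.Cl (its atoms stay only in 7)
Why: Magnesium-amide aminolysis of the ester gives the Weinreb amide, whose chelated tetrahedral adduct with MeMgBr resists over-addition and enolisation until quench, so the ketone forms without loss of the dioxolane stereocentre (the future C9).

Step 5
Reactants: 5 [(4E)-5-iodo-4-methylpent-4-en-1-yl](triphenyl)phosphonium iodide; 8 1-[(4S)-2,2-dimethyl-1,3-dioxolan-4-yl]ethan-1-one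
Product: 10 (4R)-4-[(2Z,6E)-7-iodo-6-methylhepta-2,6-dien-2-yl]-2,2-dimethyl-1,3-dioxolane, via phosphorus ylide 9 (not isolated)
Conditions: NaN(SiMe3)2, THF, −78 to 0 °C; then 8, −78 °C to rt
Reagents that add atoms: none
Why: Wittig olefination of a non-stabilised ylide with an α-alkoxy methyl ketone under lithium-free conditions is kinetically Z-selective, placing the C2 chain cis to the oxygenated C9 and so setting the Z C1=C10 alkene, while the low temperature protects the α-stereocentre from enolisation.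

Step 6
Reactants: 10 (4R)-4-[(2Z,6E)-7-iodo-6-methylhepta-2,6-dien-2-yl]-2,2-dimethyl-1,3-dioxolane
Product: 11 (2R,3Z,7E)-8-iodo-3,7-dimethylocta-3,7-diene-1,2-diol
Conditions: AcOH–H2O (4:1), 40 °C
Reagents that add atoms: none
Why: Acid-catalysed hydrolysis of the isopropylidene acetal frees the C8/C9 diol under conditions too mild to ionise the allylic C9–O bond or touch the alkenyl iodide.

Step 7
Reactants: 11 (2R,3Z,7E)-8-iodo-3,7-dimethylocta-3,7-diene-1,2-diol
Product: 12 (4R)-4-[(2Z,6E)-7-iodo-6-methylhepta-2,6-dien-2-yl]-2-(4-methoxyphenyl)-1,3-dioxolane (both acetal epimers)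
Conditions: 4-MeOC6H4CH(OMe)2, pyridinium p-toluenesulfonate (cat.), CH2Cl2, rt
Reagents that add atoms: 4-methoxybenzaldehyde dimethyl acetal, COC(OC)c1ccc(OC)cc1
Why: Acid-catalysed transacetalisation closes the five-membered 4-methoxybenzylidene acetal on the 1,2-diol, the new acetal carbon being a transient stereocentre of no consequence.

Step 8
Reactants: 12 (4R)-4-[(2Z,6E)-7-iodo-6-methylhepta-2,6-dien-2-yl]-2-(4-methoxyphenyl)-1,3-dioxolane
Product: 13 (2R,3Z,7E)-8-iodo-2-[(4-methoxyphenyl)methoxy]-3,7-dimethylocta-3,7-dien-1-ol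
Conditions: i-Bu2AlH, CH2Cl2, −78 to 0 °C; aq. potassium sodium tartrate
Reagents that add atoms: none
Why: Regioselective reductive opening of the benzylidene-type acetal: aluminium binds the less hindered primary oxygen, that C–O bond ionises and hydride quenches the oxocarbenium ion, leaving the PMB group on the C9 oxygen and the C8 hydroxyl free.

Step 9
Reactants: 13 (2R,3Z,7E)-8-iodo-2-[(4-methoxyphenyl)methoxy]-3,7-dimethylocta-3,7-dien-1-ol
Product: 14 (2R,3Z,7E)-8-iodo-2-[(4-methoxyphenyl)methoxy]-3,7-dimethylocta-3,7-dienal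
Conditions: Dess–Martin periodinane, NaHCO3, CH2Cl2, 0 °C; used crude at once
Reagents that add atoms: none
Why: Dess–Martin oxidation under bicarbonate buffering gives the α-alkoxy aldehyde without a basic or strongly acidic medium, so C9 is not epimerised and the β,γ-alkene does not move into conjugation.

Step 10
Reactants: 15 4-tert-butoxy-4-oxobutanoic acid; 16 (4R)-4-benzyl-1,3-thiazolidine-2-thione
Product: 17 tert-butyl 4-[(4R)-4-benzyl-2-thioxo-1,3-thiazolidin-3-yl]-4-oxobutanoate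
Conditions: EDC·HCl, 4-(dimethylamino)pyridine (cat.), CH2Cl2, 0 °C to rt
Reagents that add atoms: none
Why: Carbodiimide activation of the acid and N-acylation of the thiazolidinethione give the activated imide that serves as enolate precursor and, later, as a directly reducible acyl group.

Step 11
Reactants: 17 tert-butyl 4-[(4R)-4-benzyl-2-thioxo-1,3-thiazolidin-3-yl]-4-oxobutanoate; 14 (2R,3Z,7E)-8-iodo-2-[(4-methoxyphenyl)methoxy]-3,7-dimethylocta-3,7-dienal
Product: 19 tert-butyl (3R,4R,5R,6Z,10E)-3-{[(4R)-4-benzyl-2-thioxo-1,3-thiazolidin-3-yl]carbonyl}-4-hydroxy-11-iodo-5-[(4-methoxyphenyl)methoxy]-6,10-dimethylundeca-6,10-dienoate, via titanium enolate 18 (not isolated)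
Conditions: TiCl4 (1.05 equiv), i-Pr2NEt (1.1 equiv), N-methyl-2-pyrrolidinone (1.1 equiv), CH2Cl2, 0 °C then −78 °C; then 14, −78 to −40 °C; aq. NH4Cl
Reagents that add atoms: none
Why: Titanium-mediated auxiliary-controlled syn aldol reaction of an N-acylthiazolidinethione: the Z chlorotitanium enolate reacts through a non-chelated chair Zimmerman–Traxler transition state in which the (R)-benzyl auxiliary shields one enolate face, setting C7 (R) and C8 (R) syn, with reagent control expected to override the Cornforth preference of the α-alkoxy aldehyde, while the tert-butyl ester resists acylation by the C8 aldolate.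

Step 12
Reactants: 19 tert-butyl (3R,4R,5R,6Z,10E)-3-{[(4R)-4-benzyl-2-thioxo-1,3-thiazolidin-3-yl]carbonyl}-4-hydroxy-11-iodo-5-[(4-methoxyphenyl)methoxy]-6,10-dimethylundeca-6,10-dienoate
Product: 22 (3R,4R,5R,6Z,10E)-3-{[(4R)-4-benzyl-2-thioxo-1,3-thiazolidin-3-yl]carbonyl}-4-[(tert-butyldimethylsilyl)oxy]-11-iodo-5-[(4-methoxyphenyl)methoxy]-6,10-dimethylundeca-6,10-dienoic acid, via silyl ether 20 (not isolated), via trimethylsilyl ester 21 (not isolated)
Conditions: TBSOTf, 2,6-lutidine, CH2Cl2, −78 °C; then TMSOTf, 0 °C to rt; pH 5 aqueous work-up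
Reagents that add atoms: tert-butyldimethylsilyl trifluoromethanesulfonate, CC(C)(C)[Si](C)(C)OS(=O)(=O)C(F)(F)F (trimethylsilyl trifluoromethanesulfonate leaves atoms only in 21)
Why: Silyl triflate silylation protects the C8 hydroxyl, and TMSOTf then cleaves the tert-butyl ester by O-silylation and loss of the tert-butyl cation as isobutene, the silyl ester being hydrolysed on work-up, while 2,6-lutidine keeps the medium non-acidic for the PMB ether and the thioimide.

Step 13
Reactants: 22 (3R,4R,5R,6Z,10E)-3-{[(4R)-4-benzyl-2-thioxo-1,3-thiazolidin-3-yl]carbonyl}-4-[(tert-butyldimethylsilyl)oxy]-11-iodo-5-[(4-methoxyphenyl)methoxy]-6,10-dimethylundeca-6,10-dienoic acid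
Product: 23 methyl (3R,4R,5R,6Z,10E)-3-{[(4R)-4-benzyl-2-thioxo-1,3-thiazolidin-3-yl]carbonyl}-4-[(tert-butyldimethylsilyl)oxy]-11-iodo-5-[(4-methoxyphenyl)methoxy]-6,10-dimethylundeca-6,10-dienoate
Conditions: TMSCHN2, MeOH–toluene (1:4), 0 °C
Reagents that add atoms: (trimethylsilyl)diazomethane, C[Si](C)(C)C=[N+]=[N-]
Why: Methylation of the carboxylic acid by trimethylsilyldiazomethane in methanol is fast and neutral, so the electrophilic thioimide and the silyl ether are untouched and the C12 methyl ester needed for the lactonisation appears only after C8 is blocked.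

Step 14
Reactants: 23 methyl (3R,4R,5R,6Z,10E)-3-{[(4R)-4-benzyl-2-thioxo-1,3-thiazolidin-3-yl]carbonyl}-4-[(tert-butyldimethylsilyl)oxy]-11-iodo-5-[(4-methoxyphenyl)methoxy]-6,10-dimethylundeca-6,10-dienoate
Product: 24 methyl (3R,4R,5R,6Z,10E)-4-[(tert-butyldimethylsilyl)oxy]-3-formyl-11-iodo-5-[(4-methoxyphenyl)methoxy]-6,10-dimethylundeca-6,10-dienoate
Conditions: i-Bu2AlH (1.2 equiv), CH2Cl2, −78 °C, until the yellow colour fades; aq. potassium sodium tartrate
Reagents that add atoms: none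
Why: Hydride adds to the highly activated N-acylthiazolidinethione far faster than to the methyl ester at −78 °C and the tetrahedral aluminium adduct collapses only on work-up, so the C6 aldehyde is reached directly, without a C6 alcohol that would lactonise onto C12 and without epimerising C7.

Step 15
Reactants: 24 methyl (3R,4R,5R,6Z,10E)-4-[(tert-butyldimethylsilyl)oxy]-3-formyl-11-iodo-5-[(4-methoxyphenyl)methoxy]-6,10-dimethylundeca-6,10-dienoate
Product: 26 (3aS,4R,5R,6Z,10E,11aR)-4-[(tert-butyldimethylsilyl)oxy]-5-[(4-methoxyphenyl)methoxy]-6,10-dimethyl-3a,4,5,8,9,11a-hexahydrocyclodeca[b]furan-2(3H)-one, via hydroxy ester 25 (not isolated)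
Conditions: CrCl2 (15 equiv), NiCl2 (cat.), degassed DMSO, rt, slow addition of 24 to 0.003 M; aq. NH4Cl; then pyridinium p-toluenesulfonate (cat.), CH2Cl2, rt
Reagents that add atoms: none
Why: CrCl2 reduces NiCl2 to zerovalent nickel, which inserts into the C5–I bond with retention of the E geometry and passes the alkenyl group to trivalent chromium, and the resulting alkenylchromium adds to the C6 aldehyde to give a chromium alkoxide. The closest known reaction type is the intramolecular Nozaki–Hiyama–Kishi macrocyclisation of alkenyl iodide–aldehydes, with the γ-alkoxide acylated by a pendant ester as in chromium-mediated lactone-forming carbonyl additions. The ten-membered carbocycle closes by exo attack on the aldehyde carbon (10-exo-trig), and the γ-lactone closes by 5-exo-trig acyl substitution of the C6 oxygen on the C12 methyl ester with loss of methanol, completed by the pyridinium salt if hydroxy ester 25 survives work-up. The one new stereocentre, C6, is controlled by C7 in a Felkin–Anh arrangement in which C5 approaches anti to the C7–C8 bond and past H7, so that O6 ends syn to C11 and the lactone is trans-fused (H6 anti to H7). The step needs aldehyde-over-ester chemoselectivity, which the weakly basic alkenylchromium provides, and ring closure over oligomerisation, which high dilution and the turn built into the chain by the Z C1=C10 alkene and the C7–C9 substituents should secure; both alkene geometries are retained because no stage of the cycle breaks a C=C π bond.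

Step 16
Reactants: 26 (3aS,4R,5R,6Z,10E,11aR)-4-[(tert-butyldimethylsilyl)oxy]-5-[(4-methoxyphenyl)methoxy]-6,10-dimethyl-3a,4,5,8,9,11a-hexahydrocyclodeca[b]furan-2(3H)-one
Product: 30 (3aS,4R,5R,6Z,10E,11aR)-4-[(tert-butyldimethylsilyl)oxy]-5-[(4-methoxyphenyl)methoxy]-6,10-dimethyl-3-methylidene-3a,4,5,8,9,11a-hexahydrocyclodeca[b]furan-2(3H)-one, via lithium enolate 27 (not isolated), via Mannich base 28 (not isolated), via ammonium iodide 29 (not isolated)
Conditions: LiN(i-Pr)2, THF, −78 °C; CH2=NMe2+ I−, −78 °C to rt; then MeI, MeOH, rt; then aq. NaHCO3, EtOAc, rt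
Reagents that add atoms: N,N-dimethylmethyleneiminium iodide, C=[N+](C)C.[I-] (iodomethane leaves atoms only in 29)
Why: Mannich reaction of the lactone lithium enolate with the iminium salt, N-methylation and base-induced β-elimination of trimethylamine install the exocyclic C11=C13 alkene; the transient C11 stereocentre is lost and the ethers tolerate the base.

Step 17
Reactants: 30 (3aS,4R,5R,6Z,10E,11aR)-4-[(tert-butyldimethylsilyl)oxy]-5-[(4-methoxyphenyl)methoxy]-6,10-dimethyl-3-methylidene-3a,4,5,8,9,11a-hexahydrocyclodeca[b]furan-2(3H)-one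
Product: 31 (3aS,4R,5R,6Z,10E,11aR)-4-[(tert-butyldimethylsilyl)oxy]-5-hydroxy-6,10-dimethyl-3-methylidene-3a,4,5,8,9,11a-hexahydrocyclodeca[b]furan-2(3H)-one
Conditions: DDQ, CH2Cl2/aq. NaH2PO4–Na2HPO4 buffer (pH 7), 0 °C
Reagents that add atoms: none
Why: DDQ oxidises the electron-rich PMB ether by hydride abstraction to an oxocarbenium ion that water hydrolyses, freeing the C9 hydroxyl under buffered neutral conditions that spare the silyl ether, the diene and the α-methylene lactone.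

Step 18
Reactants: 31 (3aS,4R,5R,6Z,10E,11aR)-4-[(tert-butyldimethylsilyl)oxy]-5-hydroxy-6,10-dimethyl-3-methylidene-3a,4,5,8,9,11a-hexahydrocyclodeca[b]furan-2(3H)-one; 32 angelic acid, (2Z)-2-methylbut-2-enoic acid
Product: 34 (3aS,4R,5R,6Z,10E,11aR)-4-[(tert-butyldimethylsilyl)oxy]-6,10-dimethyl-3-methylidene-2-oxo-2,3,3a,4,5,8,9,11a-octahydrocyclodeca[b]furan-5-yl (2Z)-2-methylbut-2-enoate, via mixed anhydride 33 (not isolated)
Conditions: 32, 2,4,6-Cl3C6H2COCl, Et3N, toluene, rt; then 31, 70 °C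
Reagents that add atoms: none
Why: Yamaguchi-type esterification: the alcohol attacks the less hindered angeloyl carbonyl of the mixed anhydride, and omitting a nucleophilic amine catalyst avoids the conjugate addition–elimination that would isomerise the Z acyl group to the tiglate; C9 is untouched because acylation occurs at oxygen.

Step 19
Reactants: 34 (3aS,4R,5R,6Z,10E,11aR)-4-[(tert-butyldimethylsilyl)oxy]-6,10-dimethyl-3-methylidene-2-oxo-2,3,3a,4,5,8,9,11a-octahydrocyclodeca[b]furan-5-yl (2Z)-2-methylbut-2-enoate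
Product: 35 (3aR,4R,5R,6Z,10E,11aR)-4-hydroxy-6,10-dimethyl-3-methylidene-2-oxo-2,3,3a,4,5,8,9,11a-octahydrocyclodeca[b]furan-5-yl (2Z)-2-methylbut-2-enoate
Conditions: HF·pyridine, pyridine, THF, 0 °C to rt
Reagents that add atoms: none
Why: Fluoride cleaves the Si–O bond under buffered, non-basic conditions, so the neighbouring angelate does not migrate to C8 and the cyclodecadiene is not exposed to strong acid (the descriptor at C3a changes only through ligand priorities).

Step 20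
Reactants: 35 (3aR,4R,5R,6Z,10E,11aR)-4-hydroxy-6,10-dimethyl-3-methylidene-2-oxo-2,3,3a,4,5,8,9,11a-octahydrocyclodeca[b]furan-5-yl (2Z)-2-methylbut-2-enoate
Product: 36 (3aS,4R,5R,6Z,10E,11aR)-4-(acetyloxy)-6,10-dimethyl-3-methylidene-2-oxo-2,3,3a,4,5,8,9,11a-octahydrocyclodeca[b]furan-5-yl (2Z)-2-methylbut-2-enoate (CNP0200690.1)
Conditions: Ac2O, 4-(dimethylamino)pyridine (cat.), pyridine, CH2Cl2, 0 °C to rt
Reagents that add atoms: acetic anhydride, CC(=O)OC(C)=O
Why: Acetylation of the secondary C8 hydroxyl with acetic anhydride under nucleophilic catalysis is fast at low temperature and completes the target without disturbing the angelate or the α-methylene lactone.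

**Compound list**

1 | pent-4-yn-1-ol | C#CCCCO | starting material
2 | dimethyl[(1E)-5-[(dimethylalumanyl)oxy]-2-methylpent-1-en-1-yl]alumane (not isolated) | C[Al](C)OCCC/C(C)=C/[Al](C)C | intermediate
3 | (4E)-5-iodo-4-methylpent-4-en-1-ol | OCCC/C(C)=C/I | intermediate
4 | (1E)-1,5-diiodo-2-methylpent-1-ene | ICCC/C(C)=C/I | intermediate
5 | [(4E)-5-iodo-4-methylpent-4-en-1-yl](triphenyl)phosphonium iodide | [I-].I/C=C(\C)CCC[P+](c1ccccc1)(c1ccccc1)c1ccccc1 | intermediate
6 | methyl (4S)-2,2-dimethyl-1,3-dioxolane-4-carboxylate | COC(=O)[C@@H]1COC(C)(C)O1 | starting material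
7 | (4S)-N-methoxy-N,2,2-trimethyl-1,3-dioxolane-4-carboxamide (not isolated) | CON(C)C(=O)[C@@H]1COC(C)(C)O1 | intermediate
8 | 1-[(4S)-2,2-dimethyl-1,3-dioxolan-4-yl]ethan-1-one | CC(=O)[C@@H]1COC(C)(C)O1 | intermediate
9 | [(4E)-5-iodo-4-methylpent-4-en-1-ylidene](triphenyl)phosphorane (not isolated) | I/C=C(\C)CCC=P(c1ccccc1)(c1ccccc1)c1ccccc1 | intermediate
10 | (4R)-4-[(2Z,6E)-7-iodo-6-methylhepta-2,6-dien-2-yl]-2,2-dimethyl-1,3-dioxolane | CC1(C)OC[C@H](O1)/C(C)=C\CC/C(C)=C/I | intermediate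
11 | (2R,3Z,7E)-8-iodo-3,7-dimethylocta-3,7-diene-1,2-diol | OC[C@H](O)/C(C)=C\CC/C(C)=C/I | intermediate
12 | (4R)-4-[(2Z,6E)-7-iodo-6-methylhepta-2,6-dien-2-yl]-2-(4-methoxyphenyl)-1,3-dioxolane (both acetal epimers) | COc1ccc(cc1)C1OC[C@H](O1)/C(C)=C\CC/C(C)=C/I | intermediate
13 | (2R,3Z,7E)-8-iodo-2-[(4-methoxyphenyl)methoxy]-3,7-dimethylocta-3,7-dien-1-ol | OC[C@H](OCc1ccc(OC)cc1)/C(C)=C\CC/C(C)=C/I | intermediate
14 | (2R,3Z,7E)-8-iodo-2-[(4-methoxyphenyl)methoxy]-3,7-dimethylocta-3,7-dienal | O=C[C@H](OCc1ccc(OC)cc1)/C(C)=C\CC/C(C)=C/I | intermediate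
15 | 4-tert-butoxy-4-oxobutanoic acid | CC(C)(C)OC(=O)CCC(=O)O | starting material
16 | (4R)-4-benzyl-1,3-thiazolidine-2-thione | S=C1N[C@H](Cc2ccccc2)CS1 | starting material
17 | tert-butyl 4-[(4R)-4-benzyl-2-thioxo-1,3-thiazolidin-3-yl]-4-oxobutanoate | CC(C)(C)OC(=O)CCC(=O)N1C(=S)SC[C@H]1Cc1ccccc1 | intermediate
18 | trichlorotitanium (Z)-enolate of 17 (not isolated) | CC(C)(C)OC(=O)C/C=C(\O[Ti](Cl)(Cl)Cl)N1C(=S)SC[C@H]1Cc1ccccc1 | intermediate
19 | tert-butyl (3R,4R,5R,6Z,10E)-3-{[(4R)-4-benzyl-2-thioxo-1,3-thiazolidin-3-yl]carbonyl}-4-hydroxy-11-iodo-5-[(4-methoxyphenyl)methoxy]-6,10-dimethylundeca-6,10-dienoate | CC(C)(C)OC(=O)C[C@@H](C(=O)N1C(=S)SC[C@H]1Cc1ccccc1)[C@@H](O)[C@H](OCc1ccc(OC)cc1)/C(C)=C\CC/C(C)=C/I | intermediate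
20 | 4-O-tert-butyldimethylsilyl ether of 19 (not isolated) | CC(C)(C)OC(=O)C[C@@H](C(=O)N1C(=S)SC[C@H]1Cc1ccccc1)[C@@H](O[Si](C)(C)C(C)(C)C)[C@H](OCc1ccc(OC)cc1)/C(C)=C\CC/C(C)=C/I | intermediate
21 | trimethylsilyl ester corresponding to 20 (not isolated) | C[Si](C)(C)OC(=O)C[C@@H](C(=O)N1C(=S)SC[C@H]1Cc1ccccc1)[C@@H](O[Si](C)(C)C(C)(C)C)[C@H](OCc1ccc(OC)cc1)/C(C)=C\CC/C(C)=C/I | intermediate
22 | (3R,4R,5R,6Z,10E)-3-{[(4R)-4-benzyl-2-thioxo-1,3-thiazolidin-3-yl]carbonyl}-4-[(tert-butyldimethylsilyl)oxy]-11-iodo-5-[(4-methoxyphenyl)methoxy]-6,10-dimethylundeca-6,10-dienoic acid | OC(=O)C[C@@H](C(=O)N1C(=S)SC[C@H]1Cc1ccccc1)[C@@H](O[Si](C)(C)C(C)(C)C)[C@H](OCc1ccc(OC)cc1)/C(C)=C\CC/C(C)=C/I | intermediate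
23 | methyl (3R,4R,5R,6Z,10E)-3-{[(4R)-4-benzyl-2-thioxo-1,3-thiazolidin-3-yl]carbonyl}-4-[(tert-butyldimethylsilyl)oxy]-11-iodo-5-[(4-methoxyphenyl)methoxy]-6,10-dimethylundeca-6,10-dienoate | COC(=O)C[C@@H](C(=O)N1C(=S)SC[C@H]1Cc1ccccc1)[C@@H](O[Si](C)(C)C(C)(C)C)[C@H](OCc1ccc(OC)cc1)/C(C)=C\CC/C(C)=C/I | intermediate
24 | methyl (3R,4R,5R,6Z,10E)-4-[(tert-butyldimethylsilyl)oxy]-3-formyl-11-iodo-5-[(4-methoxyphenyl)methoxy]-6,10-dimethylundeca-6,10-dienoate | COC(=O)C[C@@H](C=O)[C@@H](O[Si](C)(C)C(C)(C)C)[C@H](OCc1ccc(OC)cc1)/C(C)=C\CC/C(C)=C/I | intermediate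
25 | methyl 2-[(1S,2R,3R,4Z,8E,10R)-2-[(tert-butyldimethylsilyl)oxy]-10-hydroxy-3-[(4-methoxyphenyl)methoxy]-4,8-dimethylcyclodeca-4,8-dien-1-yl]acetate (not isolated) | COC(=O)C[C@@H]1[C@@H](O[Si](C)(C)C(C)(C)C)[C@H](OCc2ccc(OC)cc2)/C(C)=C\CC/C(C)=C/[C@H]1O | intermediate
26 | (3aS,4R,5R,6Z,10E,11aR)-4-[(tert-butyldimethylsilyl)oxy]-5-[(4-methoxyphenyl)methoxy]-6,10-dimethyl-3a,4,5,8,9,11a-hexahydrocyclodeca[b]furan-2(3H)-one | O=C1C[C@@H]2[C@@H](O[Si](C)(C)C(C)(C)C)[C@H](OCc3ccc(OC)cc3)/C(C)=C\CC/C(C)=C/[C@H]2O1 | intermediate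
27 | lithium enolate of 26 (not isolated) | [Li]OC1=C[C@@H]2[C@@H](O[Si](C)(C)C(C)(C)C)[C@H](OCc3ccc(OC)cc3)/C(C)=C\CC/C(C)=C/[C@H]2O1 | intermediate
28 | 3-[(dimethylamino)methyl] derivative of 26, C3 epimers (not isolated) | CN(C)CC1C(=O)O[C@@H]2/C=C(\C)CC/C=C(/C)[C@@H](OCc3ccc(OC)cc3)[C@H](O[Si](C)(C)C(C)(C)C)[C@@H]12 | intermediate
29 | N,N,N-trimethylammonium iodide of 28 (not isolated) | C[N+](C)(C)CC1C(=O)O[C@@H]2/C=C(\C)CC/C=C(/C)[C@@H](OCc3ccc(OC)cc3)[C@H](O[Si](C)(C)C(C)(C)C)[C@@H]12.[I-] | intermediate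
30 | (3aS,4R,5R,6Z,10E,11aR)-4-[(tert-butyldimethylsilyl)oxy]-5-[(4-methoxyphenyl)methoxy]-6,10-dimethyl-3-methylidene-3a,4,5,8,9,11a-hexahydrocyclodeca[b]furan-2(3H)-one | C=C1C(=O)O[C@@H]2/C=C(\C)CC/C=C(/C)[C@@H](OCc3ccc(OC)cc3)[C@H](O[Si](C)(C)C(C)(C)C)[C@@H]12 | intermediate
31 | (3aS,4R,5R,6Z,10E,11aR)-4-[(tert-butyldimethylsilyl)oxy]-5-hydroxy-6,10-dimethyl-3-methylidene-3a,4,5,8,9,11a-hexahydrocyclodeca[b]furan-2(3H)-one | C=C1C(=O)O[C@@H]2/C=C(\C)CC/C=C(/C)[C@@H](O)[C@H](O[Si](C)(C)C(C)(C)C)[C@@H]12 | intermediate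
32 | angelic acid, (2Z)-2-methylbut-2-enoic acid | C/C=C(/C)C(=O)O | starting material
33 | (2Z)-2-methylbut-2-enoic 2,4,6-trichlorobenzoic anhydride (not isolated) | C/C=C(/C)C(=O)OC(=O)c1c(Cl)cc(Cl)cc1Cl | intermediate
34 | (3aS,4R,5R,6Z,10E,11aR)-4-[(tert-butyldimethylsilyl)oxy]-6,10-dimethyl-3-methylidene-2-oxo-2,3,3a,4,5,8,9,11a-octahydrocyclodeca[b]furan-5-yl (2Z)-2-methylbut-2-enoate | C=C1C(=O)O[C@@H]2/C=C(\C)CC/C=C(/C)[C@@H](OC(=O)/C(C)=C\C)[C@H](O[Si](C)(C)C(C)(C)C)[C@@H]12 | intermediate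
35 | (3aR,4R,5R,6Z,10E,11aR)-4-hydroxy-6,10-dimethyl-3-methylidene-2-oxo-2,3,3a,4,5,8,9,11a-octahydrocyclodeca[b]furan-5-yl (2Z)-2-methylbut-2-enoate | C=C1C(=O)O[C@@H]2/C=C(\C)CC/C=C(/C)[C@@H](OC(=O)/C(C)=C\C)[C@H](O)[C@@H]12 | intermediate
36 | (3aS,4R,5R,6Z,10E,11aR)-4-(acetyloxy)-6,10-dimethyl-3-methylidene-2-oxo-2,3,3a,4,5,8,9,11a-octahydrocyclodeca[b]furan-5-yl (2Z)-2-methylbut-2-enoate | C=C1C(=O)O[C@@H]2/C=C(\C)CC/C=C(/C)[C@@H](OC(=O)/C(C)=C\C)[C@H](OC(C)=O)[C@@H]12 | target

**Summary**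

Total step count: 20.
Longest linear sequence: 18 steps, from pent-4-yn-1-ol 1 to target 36 (steps 1–3, 5–9, 11–20).

Steps most likely to fail:

1. Step 15 (ring closure). The risk is attack of the alkenylchromium on the other aldehyde face, if the ring-forming conformation overrides the Felkin–Anh preference; this gives the C6 epimer and from it the cis-fused lactone. Oligomerisation at insufficient dilution is the second concern. The fallback sets out from 24 and returns at 26. The same chromium-mediated closure is taken through to the cis-fused lactone F1. LiOH (THF–H2O, 0 °C, cold acidification to pH 5) opens it to the γ-hydroxy acid F2. Mitsunobu lactonisation (PPh3, diisopropyl azodicarboxylate, toluene, 0 °C) then displaces the activated C6 oxygen by the carboxylate with inversion to give 26. The lactone C6–O bond is thus made by SN2 displacement instead of by acylation of a C6 alkoxide.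

2. Step 11 (aldol). The risk is eroded facial selectivity, because the aldehyde face that the auxiliary-controlled enolate must attack is opposed to the intrinsic Cornforth preference of the α-alkoxy aldehyde. Epimerisation at C9 or migration of the β,γ-alkene under titanium Lewis acidity is a further concern. The fallback sets out from 15 and 14 and returns at 24.
   - 15 is joined to (4R)-4-benzyl-1,3-oxazolidin-2-one through its pivalic mixed anhydride (PivCl, Et3N, LiCl, THF) to give the oxazolidinone imide F3.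
   - Bu2BOTf and i-Pr2NEt (CH2Cl2, −78 to 0 °C) give the dibutylboron Z-enolate F4, which adds to 14 at −78 °C through a tight boron-centred chair transition state (buffered H2O2 work-up) to give the syn adduct F5.
   - TBSOTf/2,6-lutidine and then TMSOTf give, by way of the silyl ether F6 and the trimethylsilyl ester F7, the acid F8.
   - TMSCHN2 gives the methyl ester F9.
   - LiSEt (EtSH, n-BuLi, THF, 0 °C) displaces the auxiliary to give the thioester F10.
   - i-Bu2AlH (CH2Cl2, −78 °C) reduces the thioester, which reacts faster than the methyl ester, to the aldehyde 24.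

3. Step 18 (angeloylation). The risk is slow acylation of the C9 hydroxyl, which is flanked by C10 and the C8 silyl ether, so that prolonged heating isomerises the angeloyl donor from Z to E before esterification is complete. The fallback sets out from 30 and returns at 36; it reverses the order of the two acylations so that the angelate goes on last beside a small acetate. HF·pyridine (THF, pyridine) gives the C8 alcohol F11. Ac2O, 4-(dimethylamino)pyridine and pyridine give the C8 acetate F12. DDQ (buffered CH2Cl2) releases the C9 alcohol F13. The mixed anhydride 33 (Et3N, toluene, 60 °C) then acylates the less shielded C9 hydroxyl to give 36.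

**Further compounds**

F1 | step 15 | (3aS,4R,5R,6Z,10E,11aS)-4-[(tert-butyldimethylsilyl)oxy]-5-[(4-methoxyphenyl)methoxy]-6,10-dimethyl-3a,4,5,8,9,11a-hexahydrocyclodeca[b]furan-2(3H)-one (cis-fused C6 epimer of 26) | O=C1C[C@@H]2[C@@H](O[Si](C)(C)C(C)(C)C)[C@H](OCc3ccc(OC)cc3)/C(C)=C\CC/C(C)=C/[C@@H]2O1
F2 | step 15 | 2-[(1S,2R,3R,4Z,8E,10S)-2-[(tert-butyldimethylsilyl)oxy]-10-hydroxy-3-[(4-methoxyphenyl)methoxy]-4,8-dimethylcyclodeca-4,8-dien-1-yl]acetic acid | OC(=O)C[C@@H]1[C@@H](O[Si](C)(C)C(C)(C)C)[C@H](OCc2ccc(OC)cc2)/C(C)=C\CC/C(C)=C/[C@@H]1O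
F3 | step 11 | tert-butyl 4-[(4R)-4-benzyl-2-oxo-1,3-oxazolidin-3-yl]-4-oxobutanoate | CC(C)(C)OC(=O)CCC(=O)N1C(=O)OC[C@H]1Cc1ccccc1
F4 | step 11 | dibutylboron (Z)-enolate of F3 | CC(C)(C)OC(=O)C/C=C(\OB(CCCC)CCCC)N1C(=O)OC[C@H]1Cc1ccccc1
F5 | step 11 | tert-butyl (3R,4R,5R,6Z,10E)-3-{[(4R)-4-benzyl-2-oxo-1,3-oxazolidin-3-yl]carbonyl}-4-hydroxy-11-iodo-5-[(4-methoxyphenyl)methoxy]-6,10-dimethylundeca-6,10-dienoate | CC(C)(C)OC(=O)C[C@@H](C(=O)N1C(=O)OC[C@H]1Cc1ccccc1)[C@@H](O)[C@H](OCc1ccc(OC)cc1)/C(C)=C\CC/C(C)=C/I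
F6 | step 11 | 4-O-tert-butyldimethylsilyl ether of F5 | CC(C)(C)OC(=O)C[C@@H](C(=O)N1C(=O)OC[C@H]1Cc1ccccc1)[C@@H](O[Si](C)(C)C(C)(C)C)[C@H](OCc1ccc(OC)cc1)/C(C)=C\CC/C(C)=C/I
F7 | step 11 | trimethylsilyl ester corresponding to F6 | C[Si](C)(C)OC(=O)C[C@@H](C(=O)N1C(=O)OC[C@H]1Cc1ccccc1)[C@@H](O[Si](C)(C)C(C)(C)C)[C@H](OCc1ccc(OC)cc1)/C(C)=C\CC/C(C)=C/I
F8 | step 11 | (3R,4R,5R,6Z,10E)-3-{[(4R)-4-benzyl-2-oxo-1,3-oxazolidin-3-yl]carbonyl}-4-[(tert-butyldimethylsilyl)oxy]-11-iodo-5-[(4-methoxyphenyl)methoxy]-6,10-dimethylundeca-6,10-dienoic acid | OC(=O)C[C@@H](C(=O)N1C(=O)OC[C@H]1Cc1ccccc1)[C@@H](O[Si](C)(C)C(C)(C)C)[C@H](OCc1ccc(OC)cc1)/C(C)=C\CC/C(C)=C/I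
F9 | step 11 | methyl (3R,4R,5R,6Z,10E)-3-{[(4R)-4-benzyl-2-oxo-1,3-oxazolidin-3-yl]carbonyl}-4-[(tert-butyldimethylsilyl)oxy]-11-iodo-5-[(4-methoxyphenyl)methoxy]-6,10-dimethylundeca-6,10-dienoate | COC(=O)C[C@@H](C(=O)N1C(=O)OC[C@H]1Cc1ccccc1)[C@@H](O[Si](C)(C)C(C)(C)C)[C@H](OCc1ccc(OC)cc1)/C(C)=C\CC/C(C)=C/I
F10 | step 11 | methyl (3R,4R,5R,6Z,10E)-4-[(tert-butyldimethylsilyl)oxy]-3-[(ethylsulfanyl)carbonyl]-11-iodo-5-[(4-methoxyphenyl)methoxy]-6,10-dimethylundeca-6,10-dienoate | COC(=O)C[C@@H](C(=O)SCC)[C@@H](O[Si](C)(C)C(C)(C)C)[C@H](OCc1ccc(OC)cc1)/C(C)=C\CC/C(C)=C/I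
F11 | step 18 | (3aR,4R,5R,6Z,10E,11aR)-4-hydroxy-5-[(4-methoxyphenyl)methoxy]-6,10-dimethyl-3-methylidene-3a,4,5,8,9,11a-hexahydrocyclodeca[b]furan-2(3H)-one | C=C1C(=O)O[C@@H]2/C=C(\C)CC/C=C(/C)[C@@H](OCc3ccc(OC)cc3)[C@H](O)[C@@H]12
F12 | step 18 | (3aS,4R,5R,6Z,10E,11aR)-5-[(4-methoxyphenyl)methoxy]-6,10-dimethyl-3-methylidene-2-oxo-2,3,3a,4,5,8,9,11a-octahydrocyclodeca[b]furan-4-yl acetate | C=C1C(=O)O[C@@H]2/C=C(\C)CC/C=C(/C)[C@@H](OCc3ccc(OC)cc3)[C@H](OC(C)=O)[C@@H]12
F13 | step 18 | (3aS,4R,5R,6Z,10E,11aR)-5-hydroxy-6,10-dimethyl-3-methylidene-2-oxo-2,3,3a,4,5,8,9,11a-octahydrocyclodeca[b]furan-4-yl acetate | C=C1C(=O)O[C@@H]2/C=C(\C)CC/C=C(/C)[C@@H](O)[C@H](OC(C)=O)[C@@H]12
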